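**Plan**

- Numbering is that of the labdane skeleton: ring A = C1–C5/C10, ring B = C5–C10, C17 on C8, C18 (CH2OH) and C19 (CH3) on C4, C20 on C10, side chain C11–C12–C13, lactone C14–C15(=O)–O–C16.
- The retrosynthesis cuts C3–H, C4–C18 and C5–H (reduction and reductive hydroxymethylation of a ring A enone), lowers C17 from formyl to methyl, cuts C9–O (oxa-Michael), then C6–C7 and C8–C9 together (annulation with acrolein), then C11=C12 (Wittig), and last the ring A enone (Michael addition and aldol condensation).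
- The enabling feature: C6 is the γ-carbon of the ring A enone (C3=O, C4=C5) and C9 is a ketone carbon on the quaternary C10, 1,4 to C6. This donor/acceptor pair takes up acrolein as C7–C8–C17 and closes ring B.
- Forward order: ring A, side chain, ring B (key step), spiro-ether ring, C17 methyl, then the ring A stereocentres.
- Stereochemistry: C10 from a catalytic asymmetric Michael addition; C13 from a Sharpless epoxidation; C9 by axial O-attack anti to C20; C8 by equilibration (equatorial); C5, C4 and C3 under control of the angular methyl in the decalin.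

Key step: step 11

Remark: compound 14 is written as the open γ-hydroxy ketone; it is expected to sit largely as its cyclic hemiketal and to react through the open form.

**Step 1**
Reactants: 1 4-methoxy-2-methylidene-4-oxobutanoic acid (itaconic acid 4-methyl ester)
Product: 2 methyl 3-(hydroxymethyl)but-3-enoate
Conditions: BH3·SMe2 (1.1 equiv), THF, −10 to 0 °C; MeOH
Reagents that add atoms: none
Why: Borane reduces a free carboxylic acid much faster than an ester or an electron-poor 1,1-disubstituted alkene, so this chemoselective acid reduction should give the 2-substituted allylic alcohol.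

**Step 2**
Reactants: 2 methyl 3-(hydroxymethyl)but-3-enoate
Product: 3 methyl 2-[(2S)-2-(hydroxymethyl)oxiran-2-yl]acetate
Conditions: Ti(OiPr)4 (10 mol %), L-(+)-diethyl tartrate (12 mol %), t-BuOOH, 4 Å MS, CH2Cl2, −20 °C
Reagents that add atoms: tert-butyl hydroperoxide, CC(C)(C)OO
Why: Sharpless asymmetric epoxidation of a 2-substituted allylic alcohol, in which the L-(+)-tartrate ligand should deliver oxygen to the face that gives the (S)-epoxide and so sets the future C13.

**Step 3**
Reactants: 3 methyl 2-[(2S)-2-(hydroxymethyl)oxiran-2-yl]acetate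
Product: 4 methyl 2-[(2R)-2-formyloxiran-2-yl]acetate
Conditions: Dess–Martin periodinane, CH2Cl2, 0 °C
Reagents that add atoms: none
Why: Periodinane oxidation of a primary epoxy alcohol to the epoxy aldehyde runs under neutral conditions and does not touch the epoxide or the stereocentre.

**Step 4**
Reactants: 4 methyl 2-[(2R)-2-formyloxiran-2-yl]acetate
Product: 5 (3R)-3-hydroxy-5-oxooxolane-3-carbaldehyde
Conditions: BF3·OEt2 (0.2 equiv), CH2Cl2, −30 °C; then H2O
Reagents that add atoms: water, O
Why: Lewis-acid epoxide opening with participation of the ester carbonyl at the primary epoxide carbon (lactonisation through a five-membered dialkoxycarbenium ion, then hydrolysis) leaves the C13–O bond intact, so C13 is retained.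

**Step 5**
Reactants: 6 tert-butyl 2-methyl-3-oxobutanoate; 7 pent-1-en-3-one
Product: 8 tert-butyl (2S)-2-acetyl-2-methyl-5-oxoheptanoate
Conditions: 9-O-(9-phenanthryl)cupreidine or its cupreine-derived pseudoenantiomer (10 mol %, the antipode that gives the S adduct), CH2Cl2, −20 °C
Reagents that add atoms: none
Why: Bifunctional cinchona-alkaloid-catalysed enantioselective Michael addition of an α-substituted β-keto ester to a vinyl ketone, which creates the quaternary C10 under catalyst control.

**Step 6**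
Reactants: 8 tert-butyl (2S)-2-acetyl-2-methyl-5-oxoheptanoate
Product: 9 tert-butyl (1S)-1,2,3-trimethyl-4-oxocyclohex-2-ene-1-carboxylate
Conditions: pyrrolidine (0.3 equiv), AcOH (0.3 equiv), toluene, 80 °C
Reagents that add atoms: none
Why: Amine-catalysed intramolecular aldol condensation (second half of a Robinson annulation), in which the ethyl ketone enamine attacks the acetyl group and gives the tetrasubstituted enone without touching C10.

**Step 7**
Reactants: 9 tert-butyl (1S)-1,2,3-trimethyl-4-oxocyclohex-2-ene-1-carboxylate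
Product: 10 (1S)-1,2,3-trimethyl-4-oxocyclohex-2-ene-1-carboxylic acid
Conditions: TFA/CH2Cl2 (1:4), 0 °C to rt
Reagents that add atoms: none
Why: Acidolysis of the tert-butyl ester by loss of 2-methylpropene frees the acid without base, so the quaternary centre cannot be lost by retro-Michael cleavage.

**Step 8**
Reactants: 10 (1S)-1,2,3-trimethyl-4-oxocyclohex-2-ene-1-carboxylic acid
Product: 12 (4S)-2,3,4-trimethyl-4-[2-(triphenyl-λ5-phosphanylidene)acetyl]cyclohex-2-en-1-one, via acid chloride 11 (not isolated)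
Conditions: (COCl)2, DMF (cat.), CH2Cl2, 0 °C; evaporate; Ph3P=CH2 (2.1 equiv, from Ph3PCH3Br/NaHMDS), THF, −78 to 0 °C
Reagents that add atoms: methylenetriphenylphosphorane, C=P(c1ccccc1)(c1ccccc1)c1ccccc1
Why: Acylation of methylenetriphenylphosphorane by the acid chloride, with the second equivalent of ylide as base (transylidation), gives the stabilised acyl ylide, and acylation should outrun Wittig attack on the hindered enone carbonyl.

**Step 9**
Reactants: 12 (4S)-2,3,4-trimethyl-4-[2-(triphenyl-λ5-phosphanylidene)acetyl]cyclohex-2-en-1-one; 5 (3R)-3-hydroxy-5-oxooxolane-3-carbaldehyde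
Product: 13 (4S)-4-[(2E)-3-[(3S)-3-hydroxy-5-oxooxolan-3-yl]prop-2-enoyl]-2,3,4-trimethylcyclohex-2-en-1-one
Conditions: toluene, 80 °C
Reagents that add atoms: none
Why: Wittig olefination of a ketone-stabilised ylide with the α-oxygenated aldehyde joins C11 to C12 as the E-enone under neutral conditions that tolerate the lactone and the tertiary alcohol.

**Step 10**
Reactants: 13 (4S)-4-[(2E)-3-[(3S)-3-hydroxy-5-oxooxolan-3-yl]prop-2-enoyl]-2,3,4-trimethylcyclohex-2-en-1-one
Product: 14 (4S)-4-{3-[(3R)-3-hydroxy-5-oxooxolan-3-yl]propanoyl}-2,3,4-trimethylcyclohex-2-en-1-one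
Conditions: H2 (1 atm), RhCl(PPh3)3 (5 mol %), benzene/EtOH, rt
Reagents that add atoms: none
Why: Homogeneous hydrogenation with RhCl(PPh3)3 reduces the disubstituted side-chain alkene but not the tetrasubstituted ring A enone.

**Step 11**
Reactants: 14 (4S)-4-{3-[(3R)-3-hydroxy-5-oxooxolan-3-yl]propanoyl}-2,3,4-trimethylcyclohex-2-en-1-one; 15 prop-2-enal
Product: 17 (4aR)-5-{2-[(3R)-3-hydroxy-5-oxooxolan-3-yl]ethyl}-1,4a-dimethyl-2-oxo-2,3,4,4a,7,8-hexahydronaphthalene-6-carbaldehyde, via Michael adduct 16 (not isolated)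
Conditions: pyrrolidine (0.3 equiv), PhCO2H (0.3 equiv), 4 Å MS, toluene, 60 °C, slow addition of 15 (1.5 equiv)
Reagents that add atoms: none
Why: Proposed new method: pyrrolidinium benzoate should turn acrolein into its iminium ion and the ring A enone reversibly into the linear dienamine (N–C3=C4–C5=C6), whose only γ-position is the C6 methyl because C10 is quaternary; C6 adds to the iminium β-carbon (vinylogous Michael addition, bond C6–C7), the enamine of the new aldehyde then adds through C8 to the C9 ketone released from its hemiketal (bond C8–C9), and loss of water gives the conjugated enal. The closest known reactions are the amine-catalysed Robinson annulation with enals (Michael addition then aldol condensation) and the γ-selective dienamine Michael addition of β-methylcyclohexenones. Ring B is closed by a 6-(enolexo)-exo-trig aldol addition followed by dehydration, so the event is a formal [4+2] annulation between the C6/C9 donor–acceptor pair and the C7=C8 unit of acrolein. No stereocentre is created, because C8 and C9 become trigonal, and C10 and C13 are not touched. The step needs γ-attack (C6) over α-attack (C4) and α′-attack (C2): C4 is fully substituted and an adduct there cannot regain conjugation and should revert, while only the C6 adduct can close an unbridged six-membered ring onto C9 and reach the conjugated enal.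

**Step 12**
Reactants: 17 (4aR)-5-{2-[(3R)-3-hydroxy-5-oxooxolan-3-yl]ethyl}-1,4a-dimethyl-2-oxo-2,3,4,4a,7,8-hexahydronaphthalene-6-carbaldehyde
Product: 18 9α,13R-epoxy-3,17-dioxo-18-nor-8βH-labd-4-en-15,16-olide
Conditions: KOt-Bu (0.1 equiv), THF, −40 to 0 °C; AcOH
Reagents that add atoms: none
Why: Base-catalysed intramolecular oxa-Michael addition (5-exo-trig) of the tertiary C13 alkoxide to C9, where axial attack anti to the C10 methyl should set the 9α-oxygen and the epimerisable C8 should settle with the formyl group equatorial (8α).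

**Step 13**
Reactants: 18 9α,13R-epoxy-3,17-dioxo-18-nor-8βH-labd-4-en-15,16-olide
Product: 20 9α,13R-epoxy-3-oxo-18-nor-8βH-labd-4-en-15,16-olide, via tosylhydrazone 19 (not isolated)
Conditions: TsNHNH2, EtOH, rt; then catecholborane, CHCl3, 0 °C; NaOAc·3H2O, 60 °C
Reagents that add atoms: none
Why: Tosylhydrazone formation and catecholborane reduction (Caglioti-type deoxygenation) turns the aldehyde into the C17 methyl group under mild conditions that should spare the hindered enone, the lactone and the β-alkoxy linkage.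

**Step 14**
Reactants: 20 9α,13R-epoxy-3-oxo-18-nor-8βH-labd-4-en-15,16-olide
Product: 22 9α,13R-epoxy-18-hydroxy-3-oxo-5α,8βH-labdan-15,16-olide, via lithium enolate 21 (not isolated)
Conditions: Li (2.2 equiv), NH3(l)/THF, t-BuOH (1 equiv), −78 °C; isoprene; evaporate NH3; CH2O (g), THF, −78 °C; aq NH4Cl
Reagents that add atoms: formaldehyde, C=O
Why: Stork reductive alkylation, in which lithium–ammonia reduction of the 4-methyl enone gives the trans ring fusion (axial protonation at C5) and a regiodefined enolate that formaldehyde should attack from the α face, anti to the angular C10 methyl, to give the 4α-hydroxymethyl group.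

**Step 15**
Reactants: 22 9α,13R-epoxy-18-hydroxy-3-oxo-5α,8βH-labdan-15,16-olide
Product: 23 (3S,4R,5S,8R,9R,10S,13R)-3β,18-dihydroxy-9α,13-epoxylabdan-15,16-olide (CNP0274732.3)
Conditions: NaBH4, MeOH, 0 °C
Reagents that add atoms: none
Why: Borohydride reduction of the 4,4-disubstituted 3-ketone by axial hydride delivery from the α face should give the equatorial 3β-alcohol, and the lactone should survive at 0 °C.

**Compound list**

1 | 4-methoxy-2-methylidene-4-oxobutanoic acid (itaconic acid 4-methyl ester) | COC(=O)CC(=C)C(O)=O | starting material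
2 | methyl 3-(hydroxymethyl)but-3-enoate | COC(=O)CC(=C)CO | intermediate
3 | methyl 2-[(2S)-2-(hydroxymethyl)oxiran-2-yl]acetate | COC(=O)C[C@]1(CO)CO1 | intermediate
4 | methyl 2-[(2R)-2-formyloxiran-2-yl]acetate | COC(=O)C[C@]1(C=O)CO1 | intermediate
5 | (3R)-3-hydroxy-5-oxooxolane-3-carbaldehyde | O=C[C@]1(O)COC(=O)C1 | intermediate
6 | tert-butyl 2-methyl-3-oxobutanoate | CC(=O)C(C)C(=O)OC(C)(C)C | starting material
7 | pent-1-en-3-one | CCC(=O)C=C | starting material
8 | tert-butyl (2S)-2-acetyl-2-methyl-5-oxoheptanoate | CCC(=O)CC[C@@](C)(C(C)=O)C(=O)OC(C)(C)C | intermediate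
9 | tert-butyl (1S)-1,2,3-trimethyl-4-oxocyclohex-2-ene-1-carboxylate | CC1=C(C)C(=O)CC[C@]1(C)C(=O)OC(C)(C)C | intermediate
10 | (1S)-1,2,3-trimethyl-4-oxocyclohex-2-ene-1-carboxylic acid | CC1=C(C)C(=O)CC[C@]1(C)C(O)=O | intermediate
11 | (1S)-1,2,3-trimethyl-4-oxocyclohex-2-ene-1-carbonyl chloride | CC1=C(C)C(=O)CC[C@]1(C)C(Cl)=O | intermediate
12 | (4S)-2,3,4-trimethyl-4-[2-(triphenyl-λ5-phosphanylidene)acetyl]cyclohex-2-en-1-one | CC1=C(C)C(=O)CC[C@]1(C)C(=O)C=P(c2ccccc2)(c2ccccc2)c2ccccc2 | intermediate
13 | (4S)-4-[(2E)-3-[(3S)-3-hydroxy-5-oxooxolan-3-yl]prop-2-enoyl]-2,3,4-trimethylcyclohex-2-en-1-one | CC1=C(C)C(=O)CC[C@]1(C)C(=O)/C=C/[C@]2(O)COC(=O)C2 | intermediate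
14 | (4S)-4-{3-[(3R)-3-hydroxy-5-oxooxolan-3-yl]propanoyl}-2,3,4-trimethylcyclohex-2-en-1-one | CC1=C(C)C(=O)CC[C@]1(C)C(=O)CC[C@]2(O)COC(=O)C2 | intermediate
15 | prop-2-enal (acrolein) | C=CC=O | starting material
16 | 4-[(6S)-6-{3-[(3R)-3-hydroxy-5-oxooxolan-3-yl]propanoyl}-2,6-dimethyl-3-oxocyclohex-1-en-1-yl]butanal | O=CCCCC1=C(C)C(=O)CC[C@]1(C)C(=O)CC[C@]2(O)COC(=O)C2 | intermediate
17 | (4aR)-5-{2-[(3R)-3-hydroxy-5-oxooxolan-3-yl]ethyl}-1,4a-dimethyl-2-oxo-2,3,4,4a,7,8-hexahydronaphthalene-6-carbaldehyde | O=CC1=C(CC[C@]2(O)COC(=O)C2)[C@@]3(C)CCC(=O)C(C)=C3CC1 | intermediate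
18 | 9α,13R-epoxy-3,17-dioxo-18-nor-8βH-labd-4-en-15,16-olide | O=C[C@@H]1CCC2=C(C)C(=O)CC[C@]2(C)[C@@]12CC[C@@]1(COC(=O)C1)O2 | intermediate
19 | 9α,13R-epoxy-3-oxo-17-[(4-methylbenzenesulfonyl)hydrazinylidene]-18-nor-8βH-labd-4-en-15,16-olide | Cc1ccc(cc1)S(=O)(=O)N/N=C/[C@@H]1CCC2=C(C)C(=O)CC[C@]2(C)[C@@]12CC[C@@]1(COC(=O)C1)O2 | intermediate
20 | 9α,13R-epoxy-3-oxo-18-nor-8βH-labd-4-en-15,16-olide | C[C@@H]1CCC2=C(C)C(=O)CC[C@]2(C)[C@@]12CC[C@@]1(COC(=O)C1)O2 | intermediate
21 | lithium 9α,13R-epoxy-18-nor-5α,8βH-labd-3-en-15,16-olid-3-olate | C[C@@H]1CC[C@H]2C(C)=C([O-])CC[C@]2(C)[C@@]12CC[C@@]1(COC(=O)C1)O2.[Li+] | intermediate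
22 | 9α,13R-epoxy-18-hydroxy-3-oxo-5α,8βH-labdan-15,16-olide | C[C@@H]1CC[C@H]2[C@](C)(CO)C(=O)CC[C@]2(C)[C@@]12CC[C@@]1(COC(=O)C1)O2 | intermediate
23 | (3S,4R,5S,8R,9R,10S,13R)-3β,18-dihydroxy-9α,13-epoxylabdan-15,16-olide (CNP0274732.3) | C[C@@H]1CC[C@H]2[C@](C)(CO)[C@@H](O)CC[C@]2(C)[C@@]12CC[C@@]1(COC(=O)C1)O2 | target

**Step count and risks**

Total step count: 15. Longest linear sequence: 11 steps (steps 5 to 15, from 6 and 7); the four-step branch to 5 (steps 1 to 4) joins at step 9.

Steps most likely to fail: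

1. Step 11. The dienamine may not form on the hindered enone or may add through C4 or C2, acrolein may oligomerise, and the enamine aldol onto the hindered, hemiketal-masked C9 carbonyl may stall before dehydration. Fallback from 14, by a known Michael/intramolecular Horner–Wadsworth–Emmons annulation: 14 with tert-butyl 2-(diethoxyphosphoryl)acrylate and NaH in THF should give the tert-butyl enoate F1, in which the same two bonds are made and loss of phosphate makes the closure irreversible. KOt-Bu-catalysed oxa-Michael addition then gives the spiro-ether ester F2, TFA gives the acid F3, BH3·SMe2 reduces the acid chemoselectively to the primary alcohol F4, I2/PPh3/imidazole gives the iodide F5, and Bu3SnH/AIBN gives 20, where the route is rejoined.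

2. Step 12. The conjugate addition may be incomplete or may revert (retro-oxa-Michael on work-up or during step 13), and the facial selectivity at C9 may be poor. Fallback from 17: NaBH4 in MeOH/CH2Cl2 at −78 °C should reduce the aldehyde selectively to the allylic alcohol F6. Catalytic Bi(OTf)3 in CH2Cl2 should ionise F6 to the C9/C17 allyl cation, which the C13 hydroxyl captures at C9 (5-exo, axial, anti to the C10 methyl) to give the 8(17)-methylene spiro-ether F7. Rh-catalysed hydroboration (catecholborane, RhCl(PPh3)3) and NaBO3·4H2O oxidation give the primary alcohol F8 as C8 epimers. Periodinane oxidation gives 18 together with its C8 epimer F9, and DBU equilibration converts F9 into 18, where the route is rejoined.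

3. Step 14. Dissolved lithium may over-reduce the lactone, and the lithium aldolate may lose formaldehyde by retro-aldol cleavage before the quench. Fallback from 20: LiOH (1 equiv, THF/H2O) opens the lactone to the lithium hydroxy-carboxylate F10, which is inert to dissolving metal. The same reduction and formaldehyde trapping are run on F10, and acidification to pH 2 closes the lactone again to give 22.

**Further compounds**

F1 | step 11 | tert-butyl (4aS)-5-{2-[(3R)-3-hydroxy-5-oxooxolan-3-yl]ethyl}-1,4a-dimethyl-2-oxo-2,3,4,4a,7,8-hexahydronaphthalene-6-carboxylate | CC(C)(C)OC(=O)C1=C(CC[C@]2(O)COC(=O)C2)[C@@]3(C)CCC(=O)C(C)=C3CC1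
F2 | step 11 | tert-butyl 9α,13R-epoxy-3-oxo-18-nor-8βH-labd-4-en-15,16-olid-17-oate | CC(C)(C)OC(=O)[C@@H]1CCC2=C(C)C(=O)CC[C@]2(C)[C@@]12CC[C@@]1(COC(=O)C1)O2
F3 | step 11 | 9α,13R-epoxy-3-oxo-18-nor-8βH-labd-4-en-15,16-olid-17-oic acid | OC(=O)[C@@H]1CCC2=C(C)C(=O)CC[C@]2(C)[C@@]12CC[C@@]1(COC(=O)C1)O2
F4 | step 11 | 9α,13R-epoxy-17-hydroxy-3-oxo-18-nor-8βH-labd-4-en-15,16-olide | OC[C@@H]1CCC2=C(C)C(=O)CC[C@]2(C)[C@@]12CC[C@@]1(COC(=O)C1)O2
F5 | step 11 | 9α,13R-epoxy-17-iodo-3-oxo-18-nor-8βH-labd-4-en-15,16-olide | IC[C@@H]1CCC2=C(C)C(=O)CC[C@]2(C)[C@@]12CC[C@@]1(COC(=O)C1)O2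
F6 | step 12 | (4aR)-6-(hydroxymethyl)-5-{2-[(3R)-3-hydroxy-5-oxooxolan-3-yl]ethyl}-1,4a-dimethyl-4,4a,7,8-tetrahydronaphthalen-2(3H)-one | OCC1=C(CC[C@]2(O)COC(=O)C2)[C@@]3(C)CCC(=O)C(C)=C3CC1
F7 | step 12 | 9α,13R-epoxy-3-oxo-18-norlabda-4,8(17)-dien-15,16-olide | C=C1CCC2=C(C)C(=O)CC[C@]2(C)[C@@]12CC[C@@]1(COC(=O)C1)O2
F8 | step 12 | 9α,13R-epoxy-17-hydroxy-3-oxo-18-norlabd-4-en-15,16-olide (both C8 epimers) | OCC1CCC2=C(C)C(=O)CC[C@]2(C)[C@@]12CC[C@@]1(COC(=O)C1)O2
F9 | step 12 | 9α,13R-epoxy-3,17-dioxo-18-nor-8αH-labd-4-en-15,16-olide (C8 epimer of 18) | O=C[C@H]1CCC2=C(C)C(=O)CC[C@]2(C)[C@@]12CC[C@@]1(COC(=O)C1)O2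
F10 | step 14 | lithium 9α,13R-epoxy-16-hydroxy-3-oxo-18-nor-8βH-labd-4-en-15-oate | C[C@@H]1CCC2=C(C)C(=O)CC[C@]2(C)[C@@]12CC[C@](CO)(CC(=O)[O-])O2.[Li+]
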